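(The numbers of this flask are invented; the run is a simulation.)

The substrate here goes slowly: with the acid as charged and each path taken by itself, its half-life is 26 s by the path that uses acid and 110 s by the path without it.

    substrate + acid → weak acid + acid + target (k1 = 900 M⁻¹ s⁻¹)
    weak acid ⇌ conjugate base + acid, settled at all times (K2 = 1.0 × 10⁻⁵ M)
    substrate → weak acid + target (k3 = 0.0066 s⁻¹)
    weak acid + target → side product (k4 = 8.8 M⁻¹ s⁻¹)
    weak acid → by-product carried off (k5 = 0.098 s⁻¹)
    target → over-reaction product (k6 = 0.059 s⁻¹)

substrate 0.0010 M; acid 0.0300 mM; time 50 s

- part of the substrate that has reacted at 50 s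
- pH of the solution at 50 s

I work with the fraction left, which is the exponential of minus a loss constant times the time. This pseudo-first-order constant is 0.0066 s⁻¹ plus 900 M⁻¹ s⁻¹ times [acid]. With [acid] as charged it is 0.0336 s⁻¹, which leaves 18.6 % at 50 s, so 81.4 % has reacted.

Reacted substrate becomes weak acid, which leaves faster as by-product carried off, at 0.098 s⁻¹, than by the side path, at 0.00880 s⁻¹ even with target at the full charge. So I estimate mean [weak acid] as the amount passed through divided by 0.098 s⁻¹ times the time, or 0.166 mM. The balance with conjugate base then gives a mean [acid] of 0.0584 mM. The loss constant rises to 0.0592 s⁻¹, leaving 5.19 %.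

The weak link is that amount passed through: it used the low first figure and ignored weak acid and conjugate base still standing. Late on, weak acid leaves faster than substrate falls, so I estimate that it trails the substrate at 0.0791 mM. This puts [acid] at 0.0469 mM at the end, a pH of 4.33. The conjugate base standing then is the acid above its charge, 0.0169 mM. Reforged, with both forms taken off what has passed through, my mean [weak acid] is 0.174 mM and my mean [acid] 0.0593 mM. That makes 0.0600 s⁻¹ the mean loss constant, and I commit to 4.98 % left, so 95.0 % reacted.

The forecast says 94.8 % and pH 4.35, holding that “the weak acid it releases adds modestly to the proton pool”.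

The simulation gives 94.8 % reacted and pH 4.35, so my reacted figure stands 0.26 percentage points high. I carry the mean loss constant to the same charge stopped at 20 s: 0.0600 s⁻¹ leaves 30.1 %. That neighbour flask has 71.0 % reacted, and it holds 29.0 % of the substrate charged, with target at 37.9 % and over-reaction product at 31.9 %.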